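**The contest.** The target is made from the substrate and then lost again, so its course is a contest between two rates. I look for the time at which the lead changes hands.

| flask | substrate | remark | time |
|---|---|---|---|
| Sunday's | 1.3 M | run made earlier |  |
| Thursday's | 3 M | run made earlier |  |
| flask | 2.0 M |  | 4.0 d |

| run | time / d | target / % | isomer of the product A / % |
|---|---|---|---|
| Sunday's | 0.208 | 15.4 | 22.3 |
| Sunday's | 0.625 | 22.4 | 53.7 |
| Sunday's | 1.04 | 22.2 | 65.4 |
| Sunday's | 1.67 | 18.3 | 69.4 |
| Sunday's | 2.50 | 13.0 | 69.7 |
| Sunday's | 3.00 | 13.0 | 68.3 |
| Thursday's | 0.208 | 16.2 | 22.6 |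
| Thursday's | 0.625 | 24.0 | 51.3 |
| Thursday's | 1.04 | 22.2 | 61.6 |
| Thursday's | 1.67 | 17.7 | 67.2 |
| Thursday's | 2.50 | 13.8 | 67.9 |
| Thursday's | 3.00 | 15.2 | 68.0 |

(readings scatter by 1 percentage point)

1. share of target in target plus isomer of the product A at 40 min
2. share of target in target plus isomer of the product A at 4.0 d

- the earlier runs were read with a standard deviation of 1 percentage point

**Starting rate.** Both runs lie close together, so I reckon per day in percent of the charge. I count what Sunday's two readings miss at 0.625 d as substrate. That gives a first-order constant k = 2.29 d⁻¹. The target holds 40.8 % of the two products in Sunday's first reading, so I put its starting feed at F = 0.935 d⁻¹.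

**Slowing.** The feed shrinks by the factor exp(-kt). Between 1.04 d and 2.50 d Sunday's target falls at a net constant L = 0.367 d⁻¹. With Sunday's highest target reading, I reckon that the feed meets that loss at 1.06 d, the hand-over time: the time when the target's feed falls to its loss. The factor there is 8.83 %.

**My commitment.** My hand-over comes earlier than the end, so I take the late readings of both runs for the end. Their mean share is 16.7 %. I give no number for 40 min, which lies before the first reading.

**Forecast.** It gives 50 % and 15.5 %, and says of the first: "That extrapolation is uncertain".

**Result.** The flask gives 67.6 % and 16.8 %.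

    substrate ⇌ other conformer (K = 1.20, k = 0.0740 h⁻¹)
    substrate → target (k = 0.0420 h⁻¹)
    other conformer → isomer of the product A (k = 0.970 h⁻¹)
    target ⇌ isomer of the product A (K = 4.20, k = 0.0270 h⁻¹)
    2 substrate → self-condensation product (k = 0.00110 M⁻¹ h⁻¹)
    target ⇌ isomer of the product B (K = 2.10, k = 0.0160 h⁻¹)

**What happened.** While substrate stood, the flask's target and isomer of the product A both grew, and they drew level at 0.0774 d, later than 40 min. The flask's substrate then went from 33.4 % at 0.400 d to 0.464 % at 2.00 d, and its target stood highest at 0.719 d, earlier than my 1.06 d, while its isomer of the product B rose from 1.92 % at 0.400 d to 17.7 % at 4.00 d.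

**Neighbour.** My formula for the hand-over holds no charge, so at 0.50 M it stays 1.06 d. That neighbour gives 67.6 % and 16.8 %, with 0 % of its substrate left at 4.0 d.

(The data are simulated for an exercise, noise included.)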